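## Retrosynthetic overview

1. The target comes from double O-debenzylation; its erythro (1R,2S) diol comes from a chelation-controlled reduction of an aryl ketone made by joining the 5-lithiated dihydrobenzofuran to an (S)-lactic acid Weinreb amide (fragment 3).
2. The dihydrofuran ring is the only ring formed (both benzene rings are bought). It closes by intramolecular oxa-Michael (1,6-conjugate) addition of the ring B phenol to a ring A p-quinone methide released from a 4-hydroxybenzylic alcohol; the preset C3 centre directs the trans-(2S,3S) outcome.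
3. That alcohol comes from a ring A aryl Grignard reagent (fragment 2, from o-vanillin by bromination, MOM protection, Baeyer–Villiger oxidation and benzylation) and a ring B (S)-2-arylpropanal (fragment 1).
4. Fragment 1 comes from ozonolysis of an ortho-(1,3-dimethylallyl)phenol, itself made by an aromatic Claisen rearrangement with 1,3-chirality transfer from the aryl ether of 4-bromo-2-methoxyphenol and (R,E)-pent-3-en-2-ol (Sharpless kinetic resolution, then Mitsunobu).

Assumption: the stereocentres are taken exactly as written in the SMILES, which reads as (2S,3S)-trans on the dihydrobenzofuran and (1R,2S)-erythro on the diol side chain.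

## Route

Step 1
Reactants: 1 rac-(E)-pent-3-en-2-ol
Product: 2 (2R,3E)-pent-3-en-2-ol
Conditions: Ti(OiPr)4 (10 mol%), L-(+)-diisopropyl tartrate (15 mol%), t-BuOOH (0.6 equiv), 3 Å molecular sieves, CH2Cl2, −20 °C; distil
Reagents that add atoms: none
Why: Sharpless kinetic resolution, in which the titanium tartrate catalyst epoxidises the S enantiomer much faster, so the R alcohol is recovered in high ee at about 60% conversion.

Step 2
Reactants: 2 (2R,3E)-pent-3-en-2-ol; 3 4-bromo-2-methoxyphenol
Product: 4 4-bromo-2-methoxy-1-{[(2S,3E)-pent-3-en-2-yl]oxy}benzene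
Conditions: PPh3, DIAD, THF, 0 °C to rt
Reagents that add atoms: none
Why: Mitsunobu etherification is an SN2 displacement of the activated alcohol by the phenoxide, so the carbinol centre inverts from R to S.

Step 3
Reactants: 4 4-bromo-2-methoxy-1-{[(2S,3E)-pent-3-en-2-yl]oxy}benzene
Product: 6 4-bromo-2-methoxy-6-[(2R,3E)-pent-3-en-2-yl]phenol, via dienone 5 (not isolated)
Conditions: Eu(fod)3 (10 mol%; fod = 6,6,7,7,8,8,8-heptafluoro-2,2-dimethyloctane-3,5-dionate), CHCl3, 50 °C
Reagents that add atoms: none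
Why: Lewis-acid-catalysed aromatic Claisen ([3,3]-sigmatropic) rearrangement to the only free ortho position runs suprafacially through a chair transition state with the α-methyl group equatorial, so the S ether centre is relayed into the R benzylic centre with an E alkene before the dienone enolises.

Step 4
Reactants: 6 4-bromo-2-methoxy-6-[(2R,3E)-pent-3-en-2-yl]phenol
Product: 7 5-bromo-1-methoxy-2-(methoxymethoxy)-3-[(2R,3E)-pent-3-en-2-yl]benzene
Conditions: MOMCl, iPr2NEt, CH2Cl2, 0 °C to reflux
Reagents that add atoms: chloromethyl methyl ether, COCCl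
Why: O-alkylation of the phenol (Williamson-type acetal formation) masks it for the ozone and Grignard steps and does not touch the stereocentre.

Step 5
Reactants: 7 5-bromo-1-methoxy-2-(methoxymethoxy)-3-[(2R,3E)-pent-3-en-2-yl]benzene
Product: 9 (2S)-2-[5-bromo-3-methoxy-2-(methoxymethoxy)phenyl]propanal, via ozonide 8 (not isolated)
Conditions: O3, CH2Cl2, −78 °C (stop at first excess); then PPh3, −78 to 0 °C; crude aldehyde used at once
Reagents that add atoms: ozone, [O-][O+]=O
Why: Ozonolysis (Criegee mechanism) cleaves the disubstituted alkene far faster than the bromoarene, and the cold reductive work-up gives the α-aryl aldehyde without touching the stereocentre, whose descriptor changes from R to S only because the CIP priorities change.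

Step 6
Reactants: 10 2-hydroxy-3-methoxybenzaldehyde (o-vanillin)
Product: 11 5-bromo-2-hydroxy-3-methoxybenzaldehyde
Conditions: Br2, NaOAc, AcOH, rt
Reagents that add atoms: bromine, BrBr
Why: Electrophilic aromatic bromination goes para to the phenolic OH, the strongest director, which is also meta to the aldehyde.

Step 7
Reactants: 11 5-bromo-2-hydroxy-3-methoxybenzaldehyde
Product: 12 5-bromo-3-methoxy-2-(methoxymethoxy)benzaldehyde
Conditions: MOMCl, iPr2NEt, CH2Cl2, 0 °C to rt
Reagents that add atoms: chloromethyl methyl ether, COCCl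
Why: O-alkylation of the acidic salicylaldehyde phenol installs the acid-labile group that later frees the ring A para-OH for quinone methide formation.

Step 8
Reactants: 12 5-bromo-3-methoxy-2-(methoxymethoxy)benzaldehyde
Product: 14 5-bromo-3-methoxy-2-(methoxymethoxy)phenol, via aryl formate 13 (not isolated)
Conditions: mCPBA, CH2Cl2, rt; then K2CO3 (cat.), MeOH, rt
Reagents that add atoms: 3-chloroperoxybenzoic acid, OOC(=O)c1cccc(Cl)c1
Why: Baeyer–Villiger oxidation of an ortho-alkoxybenzaldehyde proceeds with aryl migration to the formate, which methanolysis converts to the phenol.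

Step 9
Reactants: 14 5-bromo-3-methoxy-2-(methoxymethoxy)phenol
Product: 15 1-(benzyloxy)-5-bromo-3-methoxy-2-(methoxymethoxy)benzene
Conditions: BnBr, K2CO3, DMF, rt
Reagents that add atoms: benzyl bromide, BrCc1ccccc1
Why: Williamson ether synthesis puts the hydrogenolysable benzyl group on the oxygen that ends as the free ring A phenol.

Step 10
Reactants: 15 1-(benzyloxy)-5-bromo-3-methoxy-2-(methoxymethoxy)benzene; 9 (2S)-2-[5-bromo-3-methoxy-2-(methoxymethoxy)phenyl]propanal
Product: 17 (2S)-1-[3-(benzyloxy)-5-methoxy-4-(methoxymethoxy)phenyl]-2-[5-bromo-3-methoxy-2-(methoxymethoxy)phenyl]propan-1-ol (both C1 epimers), via aryl Grignard reagent 16 (not isolated)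
Conditions: 15 (1.5 equiv), Mg turnings, THF, 45 °C; then 9, THF, −78 °C; H2O quench
Reagents that add atoms: none
Why: Grignard 1,2-addition at −78 °C outruns enolisation of the α-aryl aldehyde so the 2S centre is kept, while the new carbinol centre (Felkin–Anh-biased mixture) is erased in the next step.

Step 11
Reactants: 17 (2S)-1-[3-(benzyloxy)-5-methoxy-4-(methoxymethoxy)phenyl]-2-[5-bromo-3-methoxy-2-(methoxymethoxy)phenyl]propan-1-ol
Product: 20 2-(benzyloxy)-4-[(2S,3S)-5-bromo-7-methoxy-3-methyl-2,3-dihydro-1-benzofuran-2-yl]-6-methoxyphenol, via triol 18 (not isolated), via p-quinone methide 19 (not isolated)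
Conditions: HCl (1.25 M in MeOH), 45 °C; then evaporate, p-TsOH·H2O (5 mol%), CH2Cl2, rt
Reagents that add atoms: none
Why: Acid removes both MOM groups as dimethoxymethane, the 4-hydroxybenzylic alcohol loses water to the p-quinone methide (reacting as its O-protonated form), and the ring B phenol adds to the exocyclic carbon in a 5-exo-trig intramolecular oxa-Michael (1,6-conjugate) addition whose reversibility places the new C2 aryl group trans to the fixed C3 methyl group, giving 2S,3S.

Step 12
Reactants: 20 2-(benzyloxy)-4-[(2S,3S)-5-bromo-7-methoxy-3-methyl-2,3-dihydro-1-benzofuran-2-yl]-6-methoxyphenol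
Product: 21 (2S,3S)-2-[3-(benzyloxy)-4,5-dimethoxyphenyl]-5-bromo-7-methoxy-3-methyl-2,3-dihydro-1-benzofuran
Conditions: MeI, K2CO3, DMF, rt
Reagents that add atoms: iodomethane, CI
Why: Williamson methylation caps the phenol that served as the quinone methide trigger, which also removes the pathway for ring opening and fixes both ring stereocentres.

Step 13
Reactants: 22 ethyl (2S)-2-hydroxypropanoate (ethyl (S)-lactate)
Product: 23 ethyl (2S)-2-(benzyloxy)propanoate
Conditions: BnOC(=NH)CCl3, TfOH (cat.), cyclohexane/CH2Cl2, rt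
Reagents that add atoms: benzyl 2,2,2-trichloroacetimidate, N=C(OCc1ccccc1)C(Cl)(Cl)Cl
Why: Acid-catalysed O-benzylation with the trichloroacetimidate avoids base, so the α-stereocentre of the lactate is not epimerised.

Step 14
Reactants: 23 ethyl (2S)-2-(benzyloxy)propanoate
Product: 24 (2S)-2-(benzyloxy)-N-methoxy-N-methylpropanamide
Conditions: MeNH(OMe)·HCl, iPrMgCl, THF, −20 °C; 1 M HCl quench
Reagents that add atoms: N,O-dimethylhydroxylamine hydrochloride, CNOC.Cl
Why: Aminolysis of the ester by the chloromagnesium amide made in the flask (Weinreb amide formation) is fast at −20 °C and leaves the stereocentre intact.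

Step 15
Reactants: 21 (2S,3S)-2-[3-(benzyloxy)-4,5-dimethoxyphenyl]-5-bromo-7-methoxy-3-methyl-2,3-dihydro-1-benzofuran; 24 (2S)-2-(benzyloxy)-N-methoxy-N-methylpropanamide
Product: 26 (2S)-2-(benzyloxy)-1-{(2S,3S)-2-[3-(benzyloxy)-4,5-dimethoxyphenyl]-7-methoxy-3-methyl-2,3-dihydro-1-benzofuran-5-yl}propan-1-one, via aryllithium 25 (not isolated)
Conditions: n-BuLi, THF, −78 °C; then 24, −78 to −40 °C; AcOH quench at −78 °C
Reagents that add atoms: none
Why: Bromine–lithium exchange followed by Weinreb ketone synthesis stops at the ketone because the chelated tetrahedral adduct survives until the cold acidic quench, which also avoids epimerising the α-benzyloxy centre.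

Step 16
Reactants: 26 (2S)-2-(benzyloxy)-1-{(2S,3S)-2-[3-(benzyloxy)-4,5-dimethoxyphenyl]-7-methoxy-3-methyl-2,3-dihydro-1-benzofuran-5-yl}propan-1-one
Product: 27 (1R,2S)-2-(benzyloxy)-1-{(2S,3S)-2-[3-(benzyloxy)-4,5-dimethoxyphenyl]-7-methoxy-3-methyl-2,3-dihydro-1-benzofuran-5-yl}propan-1-ol
Conditions: Zn(BH4)2 (preformed solution in Et2O), Et2O, −20 to 0 °C
Reagents that add atoms: none
Why: Chelation-controlled (Cram chelate) reduction, in which zinc bridges the carbonyl and benzyloxy oxygens and hydride attacks the face opposite the methyl group, gives the anti (erythro) 1R,2S alcohol.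

Step 17
Reactants: 27 (1R,2S)-2-(benzyloxy)-1-{(2S,3S)-2-[3-(benzyloxy)-4,5-dimethoxyphenyl]-7-methoxy-3-methyl-2,3-dihydro-1-benzofuran-5-yl}propan-1-ol
Product: 28 (1R,2S)-1-[(2S,3S)-2-(3-hydroxy-4,5-dimethoxyphenyl)-7-methoxy-3-methyl-2,3-dihydro-1-benzofuran-5-yl]propane-1,2-diol (CNP0229216.1)
Conditions: H2 (1 atm), Pd/C (10%), EtOAc, rt; stop at full conversion
Reagents that add atoms: none
Why: Catalytic hydrogenolysis cleaves both O-benzyl ethers under neutral conditions faster than the cyclic benzylic ether or the benzylic alcohol, and no stereocentre is involved.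

## Compound list

1 | rac-(E)-pent-3-en-2-ol | C/C=C/C(C)O | starting material
2 | (2R,3E)-pent-3-en-2-ol | C/C=C/[C@@H](C)O | intermediate
3 | 4-bromo-2-methoxyphenol | COc1cc(Br)ccc1O | starting material
4 | 4-bromo-2-methoxy-1-{[(2S,3E)-pent-3-en-2-yl]oxy}benzene | C/C=C/[C@H](C)Oc1ccc(Br)cc1OC | intermediate
5 | (6R)-4-bromo-2-methoxy-6-[(2R,3E)-pent-3-en-2-yl]cyclohexa-2,4-dien-1-one (ring centre as set by the chair transition state, lost on enolisation) | C/C=C/[C@@H](C)[C@@H]1C=C(Br)C=C(OC)C1=O | intermediate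
6 | 4-bromo-2-methoxy-6-[(2R,3E)-pent-3-en-2-yl]phenol | C/C=C/[C@@H](C)c1cc(Br)cc(OC)c1O | intermediate
7 | 5-bromo-1-methoxy-2-(methoxymethoxy)-3-[(2R,3E)-pent-3-en-2-yl]benzene | C/C=C/[C@@H](C)c1cc(Br)cc(OC)c1OCOC | intermediate
8 | 3-{(1S)-1-[5-bromo-3-methoxy-2-(methoxymethoxy)phenyl]ethyl}-5-methyl-1,2,4-trioxolane (ring carbons: mixture) | CC1OOC(O1)[C@@H](C)c2cc(Br)cc(OC)c2OCOC | intermediate
9 | (2S)-2-[5-bromo-3-methoxy-2-(methoxymethoxy)phenyl]propanal | O=C[C@@H](C)c1cc(Br)cc(OC)c1OCOC | intermediate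
10 | 2-hydroxy-3-methoxybenzaldehyde (o-vanillin) | COc1cccc(C=O)c1O | starting material
11 | 5-bromo-2-hydroxy-3-methoxybenzaldehyde | COc1cc(Br)cc(C=O)c1O | intermediate
12 | 5-bromo-3-methoxy-2-(methoxymethoxy)benzaldehyde | COCOc1c(OC)cc(Br)cc1C=O | intermediate
13 | 5-bromo-3-methoxy-2-(methoxymethoxy)phenyl formate | COCOc1c(OC)cc(Br)cc1OC=O | intermediate
14 | 5-bromo-3-methoxy-2-(methoxymethoxy)phenol | COCOc1c(OC)cc(Br)cc1O | intermediate
15 | 1-(benzyloxy)-5-bromo-3-methoxy-2-(methoxymethoxy)benzene | COCOc1c(OC)cc(Br)cc1OCc1ccccc1 | intermediate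
16 | [3-(benzyloxy)-5-methoxy-4-(methoxymethoxy)phenyl]magnesium bromide | COCOc1c(OC)cc([Mg]Br)cc1OCc1ccccc1 | intermediate
17 | (2S)-1-[3-(benzyloxy)-5-methoxy-4-(methoxymethoxy)phenyl]-2-[5-bromo-3-methoxy-2-(methoxymethoxy)phenyl]propan-1-ol (both C1 epimers) | COCOc1c(OC)cc(C(O)[C@@H](C)c2cc(Br)cc(OC)c2OCOC)cc1OCc1ccccc1 | intermediate
18 | (2S)-1-[3-(benzyloxy)-4-hydroxy-5-methoxyphenyl]-2-(5-bromo-2-hydroxy-3-methoxyphenyl)propan-1-ol (both C1 epimers) | COc1cc(C(O)[C@@H](C)c2cc(Br)cc(OC)c2O)cc(OCc2ccccc2)c1O | intermediate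
19 | 2-(benzyloxy)-4-[(2R)-2-(5-bromo-2-hydroxy-3-methoxyphenyl)propylidene]-6-methoxycyclohexa-2,5-dien-1-one (either alkene geometry) | COC1=CC(=C[C@@H](C)c2cc(Br)cc(OC)c2O)C=C(OCc2ccccc2)C1=O | intermediate
20 | 2-(benzyloxy)-4-[(2S,3S)-5-bromo-7-methoxy-3-methyl-2,3-dihydro-1-benzofuran-2-yl]-6-methoxyphenol | COc1cc([C@H]2Oc3c(OC)cc(Br)cc3[C@@H]2C)cc(OCc2ccccc2)c1O | intermediate
21 | (2S,3S)-2-[3-(benzyloxy)-4,5-dimethoxyphenyl]-5-bromo-7-methoxy-3-methyl-2,3-dihydro-1-benzofuran | COc1cc([C@H]2Oc3c(OC)cc(Br)cc3[C@@H]2C)cc(OCc2ccccc2)c1OC | intermediate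
22 | ethyl (2S)-2-hydroxypropanoate | CCOC(=O)[C@H](C)O | starting material
23 | ethyl (2S)-2-(benzyloxy)propanoate | CCOC(=O)[C@H](C)OCc1ccccc1 | intermediate
24 | (2S)-2-(benzyloxy)-N-methoxy-N-methylpropanamide | CON(C)C(=O)[C@H](C)OCc1ccccc1 | intermediate
25 | {(2S,3S)-2-[3-(benzyloxy)-4,5-dimethoxyphenyl]-7-methoxy-3-methyl-2,3-dihydro-1-benzofuran-5-yl}lithium | COc1cc([C@H]2Oc3c(OC)cc([Li])cc3[C@@H]2C)cc(OCc2ccccc2)c1OC | intermediate
26 | (2S)-2-(benzyloxy)-1-{(2S,3S)-2-[3-(benzyloxy)-4,5-dimethoxyphenyl]-7-methoxy-3-methyl-2,3-dihydro-1-benzofuran-5-yl}propan-1-one | COc1cc([C@H]2Oc3c(OC)cc(C(=O)[C@H](C)OCc4ccccc4)cc3[C@@H]2C)cc(OCc2ccccc2)c1OC | intermediate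
27 | (1R,2S)-2-(benzyloxy)-1-{(2S,3S)-2-[3-(benzyloxy)-4,5-dimethoxyphenyl]-7-methoxy-3-methyl-2,3-dihydro-1-benzofuran-5-yl}propan-1-ol | COc1cc([C@H]2Oc3c(OC)cc([C@@H](O)[C@H](C)OCc4ccccc4)cc3[C@@H]2C)cc(OCc2ccccc2)c1OC | intermediate
28 | (1R,2S)-1-[(2S,3S)-2-(3-hydroxy-4,5-dimethoxyphenyl)-7-methoxy-3-methyl-2,3-dihydro-1-benzofuran-5-yl]propane-1,2-diol | COc1cc([C@H]2Oc3c(OC)cc([C@@H](O)[C@H](C)O)cc3[C@@H]2C)cc(O)c1OC | target

## Step count and risks

Total step count: 17. Longest linear sequence: 11 steps (steps 1, 2, 3, 4, 5, 10, 11, 12, 15, 16, 17, from 1 to 28).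

**Step 10** is the most fragile, because the α-aryl aldehyde 9 can be enolised by the basic Grignard reagent, which lowers the yield and erodes the C3 configuration. The fallback replaces the basic carbanion by a non-basic organochromium reagent. It sets out from 15, which is converted by copper-catalysed halogen exchange (NaI, CuI, trans-N,N'-dimethylcyclohexane-1,2-diamine, dioxane, 110 °C) into 1-(benzyloxy)-5-iodo-3-methoxy-2-(methoxymethoxy)benzene F2. This iodide is coupled with 9 under Nozaki–Hiyama–Kishi conditions (CrCl2, NiCl2 cat., DMF, rt), where the aryl bromide of 9 is inert, and the sequence comes back to the route at 17.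

**Step 2** can suffer from SN2' attack and diene elimination, since the alcohol is secondary and allylic, and either pathway costs yield or ee of ether 4. The fallback sets out from 1, which is acylated (ClCO2Me, pyridine, CH2Cl2) to rac-(E)-pent-3-en-2-yl methyl carbonate F1. Phenol 3 is then O-allylated with F1 by palladium-catalysed asymmetric allylic substitution (Pd2(dba)3·CHCl3, DACH-phenyl Trost ligand, CH2Cl2, rt). The symmetrical 1,3-dimethylallyl palladium intermediate makes this enantioconvergent, so no resolution is needed. The ligand enantiomer is the one that gives the S ether, confirmed against material from step 2 by chiral HPLC. The sequence comes back at 4.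

**Step 17** may over-reduce, because the side-chain carbinol is a para-alkoxybenzylic alcohol and the ring C2–O bond is a benzylic ether, both of which palladium can hydrogenolyse. The fallback reverses the order of the last two operations. It sets out from 26, which is debenzylated first (H2, Pd/C, EtOAc) to (2S)-2-hydroxy-1-[(2S,3S)-2-(3-hydroxy-4,5-dimethoxyphenyl)-7-methoxy-3-methyl-2,3-dihydro-1-benzofuran-5-yl]propan-1-one F3, which has no benzylic alcohol. Zn(BH4)2 then reduces the free α-hydroxy ketone through its zinc alkoxide chelate with the same anti selectivity, and the sequence comes back at the target 28.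

## Further compounds

F1 | step 2 | rac-(E)-pent-3-en-2-yl methyl carbonate | C/C=C/C(C)OC(=O)OC
F2 | step 10 | 1-(benzyloxy)-5-iodo-3-methoxy-2-(methoxymethoxy)benzene | COCOc1c(OC)cc(I)cc1OCc1ccccc1
F3 | step 17 | (2S)-2-hydroxy-1-[(2S,3S)-2-(3-hydroxy-4,5-dimethoxyphenyl)-7-methoxy-3-methyl-2,3-dihydro-1-benzofuran-5-yl]propan-1-one | COc1cc([C@H]2Oc3c(OC)cc(C(=O)[C@H](C)O)cc3[C@@H]2C)cc(O)c1OC
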